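The constants stand for no real mixture.

A ratio reads this flask: complex with one exchanged over starting complex, which at balance of the first step equals its constant 6.2 times incoming ligand over leaving ligand, all as fractions of the starting complex charged.

starting complex 38 mM; incoming ligand 0.800 equiv; leaving ligand 1.00 equiv; time 8.0 min
    starting complex + incoming ligand ⇌ leaving ligand + complex with one exchanged (K1 = 6.2, k1 = 0.82 L mol⁻¹ s⁻¹)
    complex with one exchanged + incoming ligand ⇌ leaving ligand + complex with two exchanged (K2 = 0.68, k2 = 1.5 L mol⁻¹ s⁻¹)
    complex with two exchanged + incoming ligand ⇌ leaving ligand + complex with three exchanged (K3 = 0.48, k3 = 2.6 L mol⁻¹ s⁻¹)
    leaving ligand + complex with two exchanged → side product (k4 = 0.14 L mol⁻¹ s⁻¹)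
- at 8.0 min, what has stopped the reaction, if anything has (it is still moving / all of the starting complex has reacted / the incoming ligand has run out first / forward and back rates have come level)
- amount of complex with two exchanged at 8.0 min, in percent of the starting complex charged
- amount of complex with one exchanged at 8.0 min, in percent of the starting complex charged
- the reaction counts as stopped when no species that holds the starting complex changes by six tenths of a point or more over the second half of the time
- run time (flask): 8.0 min

Work with the fraction left. With the first step taken by itself, whatever part of the starting complex has gone, the incoming ligand, the limiting reagent, has lost that part and the leaving ligand has gained it. At the charge the right-hand side stands at 4.96, and it sinks as the part gone grows, until it meets the ratio at a balance fraction left of 47.4%, a ratio of 1.11.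

The curve of the fraction left starts down with a half-life of 0.46 min, forward rate alone, and at that pace reaches the balance level in 0.500 min, which places the knee. There 52.6% is complex with one exchanged, incoming ligand stands at 0.274 and leaving ligand at 1.53. The second step is quick against the run, so the same rule puts complex with two exchanged at 6.42%. That level still leaks: reckoned at that level, side product forms at 0.0313 min⁻¹ of the charge, or 12.5% over the second half, over a point. So the reckoning says still moving, with both complexes below those levels by an amount it does not size.

The forecast gave it is still moving, 2.3% and 32.5%, on the ground that “The irreversible side reaction keeps draining the second-exchanged complex”.

The flask gives it is still moving, with 2.31% of complex with two exchanged and 34.0% of complex with one exchanged. The first step ran while incoming ligand fell to 37.5% of its charge: by 0.800 min the flask held 57.1% starting complex, and at 1.60 min it held 51.0%, above the balance level. The side reaction then ran on, reaching 12.5% by 8.00 min, and the ratio stood at 0.665, below 1.11, against 0.654 from the ligands in that flask. With 0.200 equiv of incoming ligand, the same fraction left comes to 83.7%, and that neighbour holds 84%.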